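**Retrosynthetic overview**

1. Prismatomerin ⇒ phenol desilylation and C4 carbomethoxylation (trichloroacetylation, then haloform methanolysis) of the 4‑unsubstituted tetracycle 18.
2. The bridging tetrahydrofuran (C1–O–C10) and the E‑arylidene ⇒ intramolecular oxa‑Michael/E1cB (net SN2′) of a C1 lactol onto a spiro‑butenolide carrying C11–CH(OAc)Ar. The lactol/dihydropyran ⇒ glycol cleavage of a cyclopentene (ring B).
3. The butenolide side chain ⇒ sulfenylation, aldol with 4‑(TIPSO)benzaldehyde and sulfoxide elimination on a spiro‑γ‑butyrolactone. The lactone ⇒ Baeyer–Villiger oxidation of a spirocyclobutanone built on (1R,5R)‑bicyclo[3.3.0]oct‑7‑en‑2‑one by ylide spiro‑epoxidation and seleno‑induced ring expansion.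
4. The bicyclic ketone ⇒ transannular carbenoid insertion of (3S,4R)‑3,4‑epoxycyclooctene, made by Mn(salen) epoxidation of cycloocta‑1,3‑diene; a lipase acylation raises the material to a single enantiomer.
5. Ring order: cis‑diquinane (rings A/B) → spirocyclobutanone → γ‑lactone → dihydropyran lactol (from ring B) → bridging THF.

Assumption: iridoid numbering is used from compound 5 onward. C1/C3 are the ring‑B alkene carbons (C1 on C9), C4 the ring‑B CH2, C5/C9 the ring‑fusion carbons, C6/C7 ring‑A carbons, C8 the carbonyl/spiro carbon, C10–C12 the three carbons from the cyclopropyl unit, C13 the benzylic carbon. Centres that are later erased or equilibrate (C11, C13, Se‑bearing C7, lactol C1) are carried as mixtures. The route is a design on paper; the ee and selectivity figures are expectations.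

---

**Step 1**
Reactants: 1 cycloocta‑1,3‑diene
Product: 2 (1S,8R)‑9‑oxabicyclo[6.1.0]non‑2‑ene [(3S,4R)‑3,4‑epoxycyclooctene]
Conditions: (S,S)‑Jacobsen Mn(salen)Cl (4 mol %), 4‑phenylpyridine N‑oxide (0.2 equiv), buffered NaOCl (pH 11.3), CH2Cl2, 0 °C
Reagents that add atoms: sodium hypochlorite, [Na+].[O-]Cl
Why: Jacobsen–Katsuki epoxidation of a conjugated cis‑olefin creates the first two stereocentres, with the facial sense assumed by analogy to indene and cis‑β‑methylstyrene with the (S,S) catalyst (about 85–90% ee expected), and stops at the mono‑epoxide because the remaining alkene is deactivated.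

**Step 2**
Reactants: 2 (1S,8R)‑epoxide
Product: 3 (1R,2R,5R)‑cis‑bicyclo[3.3.0]oct‑7‑en‑2‑ol (endo alcohol, about 85–90% ee)
Conditions: LiNEt2 (2.5 equiv), Et2O, reflux
Reagents that add atoms: none
Why: α‑lithiation at the allylic epoxide carbon and transannular carbenoid C–H insertion forms the cis‑fused diquinane; the C–O carbon is untouched, so epoxide chirality transfers fully to the bridgeheads.

**Step 3**
Reactants: 3 (about 85–90% ee)
Product: 4 (1R,2R,5R)‑cis‑bicyclo[3.3.0]oct‑7‑en‑2‑yl acetate (>99% ee)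
Conditions: immobilised lipase PS (Burkholderia cepacia lipase), vinyl acetate (3 equiv), MTBE, 25 °C, stop at about 90% conversion; chromatography
Reagents that add atoms: vinyl acetate, C=COC(C)=O
Why: lipase‑catalysed enantioselective transesterification acylates the (2R)‑alcohol fast (Kazlauskas rule: large bridgehead CH versus medium CH2), so the acetate is enantiopure and the minor (2S)‑enantiomer stays behind as alcohol and is removed.

**Step 4**
Reactants: 4 acetate
Product: 5 (1R,5R)‑cis‑bicyclo[3.3.0]oct‑7‑en‑2‑one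
Conditions: K2CO3, MeOH, rt; extractive work‑up into CH2Cl2 (volatile free alcohol not isolated); then Dess–Martin periodinane, NaHCO3, CH2Cl2, 0 °C → rt
Reagents that add atoms: none
Why: ester methanolysis telescoped into a neutral Dess–Martin oxidation, which avoids conjugation of the β,γ‑enone; the ring fusion can only be cis, so the bridgeheads are not scrambled.

**Step 5**
Reactants: 5 ketone
Product: 6 oxaspiropentane: dispiro[bicyclo[3.3.0]oct‑7‑ene‑2,2′‑oxirane‑3′,1″‑cyclopropane], epoxide O on the concave (endo) face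
Conditions: cyclopropyldiphenylsulfonium tetrafluoroborate (1.2 equiv), powdered KOH, DMSO, 25 °C
Reagents that add atoms: cyclopropyldiphenylsulfonium tetrafluoroborate, C1CC1[S+](c1ccccc1)c1ccccc1.F[B-](F)(F)F
Why: Trost sulfonium‑ylide spiro‑epoxidation (Corey–Chaykovsky type); the ylide attacks the carbonyl from the convex face, putting the oxygen endo.

**Step 6**
Reactants: 6 oxaspiropentane
Product: 7 2‑[1‑(trimethylsilyloxy)cyclopropyl]‑cis‑bicyclo[3.3.0]octa‑2,7‑diene
Conditions: LiNEt2, Et2O/hexane, 0 °C → rt; then TMSCl, Et3N, 0 °C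
Reagents that add atoms: chlorotrimethylsilane, C[Si](C)(C)Cl
Why: syn β‑elimination of the epoxide by the lithium amide removes the endo C7–H (syn to the endo oxygen; the exo bridgehead H is anti and not removed), giving the 1‑alkenylcyclopropanolate, which is silylated.

**Step 7**
Reactants: 7 vinylcyclopropanol TMS ether
Product: 8 3‑(phenylselanyl)spiro[bicyclo[3.3.0]oct‑7‑ene‑2,1′‑cyclobutan]‑2′‑one (SePh exo at C7; cyclobutanone CH2 on the concave face of C8, C=O carbon on the convex face)
Conditions: PhSeBr (1.0 equiv), CH2Cl2, −78 °C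
Reagents that add atoms: phenylselenenyl bromide, Br[Se]c1ccccc1
Why: electrophile‑induced cyclopropanol→cyclobutanone ring expansion (semipinacol, "substitutive spiroannulation"); PhSe+ adds from the convex face and the cyclopropane bond migrates anti, setting the C8 spiro centre with the future C10 syn to ring B.

**Step 8**
Reactants: 8 α‑selenyl spirocyclobutanone
Product: 9 spiro[bicyclo[3.3.0]octa‑3,7‑diene‑2,1′‑cyclobutan]‑2′‑one
Conditions: mCPBA (1.05 equiv), CH2Cl2, −78 °C; then i‑Pr2NH, → rt
Reagents that add atoms: none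
Why: selenoxide syn‑elimination can only go toward C6 (C8 is quaternary), installing the C6=C7 alkene; at −78 °C selenium is oxidised far faster than the alkenes or the ketone.

**Step 9**
Reactants: 9 vinyl spirocyclobutanone
Product: 10 spiro[bicyclo[3.3.0]octa‑3,7‑diene‑2,5′‑oxolan]‑2′‑one (spiro‑γ‑butyrolactone; lactone O on the convex face, syn to H‑9)
Conditions: 30% H2O2, NaOH, THF/MeOH/H2O, 0 °C; then citric acid to pH 4
Reagents that add atoms: hydrogen peroxide, OO
Why: Baeyer–Villiger oxidation of the strained cyclobutanone with migration of the quaternary allylic carbon with retention places the ring oxygen on C8; basic peroxide does not epoxidise the isolated alkenes.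

**Step 10**
Reactants: 10 spirolactone
Product: 11 3′‑(phenylsulfanyl) derivative of 10 (C11 epimers)
Conditions: LDA (2.1 equiv), THF, −78 °C; PhSSPh (1.05 equiv), DMPU, −78 → −20 °C
Reagents that add atoms: diphenyl disulfide, c1ccc(SSc2ccccc2)cc1
Why: lactone enolate sulfenylation; the second equivalent of base keeps the product as its enolate and prevents bis‑sulfenylation.

**Step 11**
Reactants: 12 4‑hydroxybenzaldehyde
Product: 13 4‑(triisopropylsilyloxy)benzaldehyde
Conditions: TIPSCl, imidazole, DMF, rt
Reagents that add atoms: chlorotriisopropylsilane, CC(C)[Si](Cl)(C(C)C)C(C)C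
Why: standard phenol silylation; the aryl TIPS ether tolerates LDA, OsO4, DBU and acid chloride/pyridine.

**Step 12**
Reactants: 11 α‑phenylthio lactone; 13 4‑(TIPSO)benzaldehyde
Product: 14 3′‑[acetoxy(4‑TIPSO‑phenyl)methyl]‑3′‑(phenylsulfanyl) derivative of 10 (diastereomer mixture at C11/C13)
Conditions: LDA (1.1 equiv), THF, −78 °C; 13 (1.2 equiv); then Ac2O (3 equiv), −78 → 0 °C
Reagents that add atoms: acetic anhydride, CC(=O)OC(C)=O
Why: aldol addition of the α‑thio enolate with in‑situ O‑acetylation of the lithium aldolate, which blocks retro‑aldol and installs the leaving group; both new centres are destroyed later.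

**Step 13**
Reactants: 14 aldol acetate
Product: 15 3′‑[acetoxy(4‑TIPSO‑phenyl)methyl]spiro[bicyclo[3.3.0]octa‑3,7‑diene‑2,5′‑furan]‑2′(5′H)‑one (butenolide, C10=C11)
Conditions: mCPBA (1.0 equiv), CH2Cl2, −78 °C; then toluene, CaCO3, 90 °C
Reagents that add atoms: none
Why: sulfoxide syn‑elimination (dehydrosulfenylation) goes into the ring, away from the acetoxy‑bearing carbon, giving the butenolide with an allylic benzylic acetate.

**Step 14**
Reactants: 15 butenolide
Product: 16 ring‑B cis‑diol of 15 (C1, C3 hydroxyls on the convex face)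
Conditions: OsO4 (5 mol %), NMO (1.1 equiv), acetone/H2O, 0 °C, monitored
Reagents that add atoms: osmium tetroxide, O=[Os](=O)(=O)=O (reoxidised by N‑methylmorpholine N‑oxide, C[N+]1([O-])CCOCC1; water, O)
Why: Upjohn dihydroxylation selects the unhindered, electron‑rich ring‑B alkene over the C6=C7 alkene (next to the quaternary acyloxy carbon) and the electron‑poor butenolide; diol configuration is irrelevant.

**Step 15**
Reactants: 16 diol
Product: 17 C1 lactol: 1‑hydroxy‑1,4a,7a‑trihydrocyclopenta[c]pyran (C3=C4 enol ether, C6=C7) spiro‑fused at C8 to the butenolide of 15 (C1 anomers)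
Conditions: NaIO4, THF/pH 7 buffer, 0 °C → rt; then PPTS (cat.), 4 Å MS, CH2Cl2, rt; used crude
Reagents that add atoms: none
Why: glycol cleavage gives the C1/C3 dialdehyde, which closes to the cis‑fused enol‑hemiacetal typical of iridoid aglycones.

**Step 16**
Reactants: 17 lactol
Product: 18 4‑descarbomethoxy‑O‑TIPS‑prismatomerin
Conditions: DBU (1.2 equiv), CH2Cl2, 0 °C → rt
Reagents that add atoms: none
Why: the lactol alkoxide adds to C10 of the butenolide (oxa‑Michael) and the enolate expels acetate (E1cB, net SN2′); C1 and C10 are fixed by the cis‑fused ring constraints from C8/C9, and the conjugated (E)‑arylidene is the thermodynamic isomer.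

**Step 17**
Reactants: 18
Product: 19 4‑(trichloroacetyl) derivative of 18
Conditions: Cl3CCOCl (3 equiv), pyridine, CH2Cl2, 0 °C → rt
Reagents that add atoms: trichloroacetyl chloride, ClC(=O)C(Cl)(Cl)Cl
Why: electrophilic C‑acylation of the enol ether at its nucleophilic β‑carbon (C4); the arylidene lactone and aryl silyl ether are inert to acid chloride/pyridine.

**Step 18**
Reactants: 19
Product: 20 O‑TIPS‑prismatomerin
Conditions: MeOH, Et3N, rt
Reagents that add atoms: methanol, CO
Why: haloform‑type cleavage (methanol adds to the trichloromethyl ketone, CCl3⁻ leaves) gives the methyl β‑alkoxyacrylate under base too mild to open the acetal or lactone.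

**Step 19**
Reactants: 20
Product: 21 prismatomerin
Conditions: TBAF, AcOH (1:1), THF, 0 °C
Reagents that add atoms: none
Why: buffered fluoride cleaves the aryl silyl ether quickly, and the acetic acid keeps the released phenoxide from attacking the arylidene lactone or acetal.

---

**Compound list**

1 | cycloocta‑1,3‑diene (Z,Z) | C1=CC=CCCCC1 | starting material
2 | (1S,8R)‑9‑oxabicyclo[6.1.0]non‑2‑ene | C1=C[C@@H]2O[C@@H]2CCCC1 | intermediate
3 | (1R,2R,5R)‑cis‑bicyclo[3.3.0]oct‑7‑en‑2‑ol (endo) | O[C@@H]1CC[C@@H]2CC=C[C@H]12 | intermediate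
4 | (1R,2R,5R)‑cis‑bicyclo[3.3.0]oct‑7‑en‑2‑yl acetate | CC(=O)O[C@@H]1CC[C@@H]2CC=C[C@H]12 | intermediate
5 | (1R,5R)‑cis‑bicyclo[3.3.0]oct‑7‑en‑2‑one | O=C1CC[C@@H]2CC=C[C@H]12 | intermediate
6 | dispiro[bicyclo[3.3.0]oct‑7‑ene‑2,2′‑oxirane‑3′,1″‑cyclopropane], O endo | C1C[C@@H]2CC=C[C@@H]2[C@]13OC34CC4 | intermediate
7 | 2‑[1‑(trimethylsilyloxy)cyclopropyl]‑cis‑bicyclo[3.3.0]octa‑2,7‑diene | C[Si](C)(C)OC1(CC1)C1=CC[C@@H]2CC=C[C@H]12 | intermediate
8 | 3‑(phenylselanyl)spiro[bicyclo[3.3.0]oct‑7‑ene‑2,1′‑cyclobutan]‑2′‑one | O=C1CC[C@@]12[C@@H]([Se]c3ccccc3)C[C@@H]3CC=C[C@H]23 | intermediate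
9 | spiro[bicyclo[3.3.0]octa‑3,7‑diene‑2,1′‑cyclobutan]‑2′‑one | O=C1CC[C@@]12C=C[C@@H]3CC=C[C@H]23 | intermediate
10 | spiro[bicyclo[3.3.0]octa‑3,7‑diene‑2,5′‑oxolan]‑2′‑one | O=C1CC[C@]2(O1)C=C[C@@H]3CC=C[C@H]23 | intermediate
11 | 3′‑(phenylsulfanyl) derivative of 10 (C11 epimers) | O=C1C(Sc4ccccc4)C[C@]2(O1)C=C[C@@H]3CC=C[C@H]23 | intermediate
12 | 4‑hydroxybenzaldehyde | Oc1ccc(C=O)cc1 | starting material
13 | 4‑(triisopropylsilyloxy)benzaldehyde | O=Cc1ccc(O[Si](C(C)C)(C(C)C)C(C)C)cc1 | intermediate
14 | 3′‑[acetoxy(4‑TIPSO‑phenyl)methyl]‑3′‑(phenylsulfanyl) derivative of 10 (mixture at C11/C13) | O=C1C(Sc4ccccc4)(C(OC(C)=O)c4ccc(O[Si](C(C)C)(C(C)C)C(C)C)cc4)C[C@]2(O1)C=C[C@@H]3CC=C[C@H]23 | intermediate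
15 | 3′‑[acetoxy(4‑TIPSO‑phenyl)methyl]spiro[bicyclo[3.3.0]octa‑3,7‑diene‑2,5′‑furan]‑2′(5′H)‑one | O=C1C(C(OC(C)=O)c4ccc(O[Si](C(C)C)(C(C)C)C(C)C)cc4)=C[C@]2(O1)C=C[C@@H]3CC=C[C@H]23 | intermediate
16 | ring‑B exo,cis‑diol of 15 | O=C1C(C(OC(C)=O)c4ccc(O[Si](C(C)C)(C(C)C)C(C)C)cc4)=C[C@]2(O1)C=C[C@@H]3C[C@@H](O)[C@@H](O)[C@H]23 | intermediate
17 | C1 lactol (1‑hydroxy‑dihydropyran, C3=C4) spiro‑butenolide with C11–CH(OAc)Ar | O=C1C(C(OC(C)=O)c4ccc(O[Si](C(C)C)(C(C)C)C(C)C)cc4)=C[C@]2(O1)C=C[C@@H]3C=COC(O)[C@H]23 | intermediate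
18 | 4‑descarbomethoxy‑O‑TIPS‑prismatomerin | C1=CO[C@@H]2O[C@H]3/C(=C\c4ccc(O[Si](C(C)C)(C(C)C)C(C)C)cc4)C(=O)O[C@]34C=C[C@H]1[C@H]24 | intermediate
19 | 4‑(trichloroacetyl) derivative of 18 | ClC(Cl)(Cl)C(=O)C1=CO[C@@H]2O[C@H]3/C(=C\c4ccc(O[Si](C(C)C)(C(C)C)C(C)C)cc4)C(=O)O[C@]34C=C[C@H]1[C@H]24 | intermediate
20 | O‑TIPS‑prismatomerin | COC(=O)C1=CO[C@@H]2O[C@H]3/C(=C\c4ccc(O[Si](C(C)C)(C(C)C)C(C)C)cc4)C(=O)O[C@]34C=C[C@H]1[C@H]24 | intermediate
21 | prismatomerin | COC(=O)C1=CO[C@@H]2O[C@H]3/C(=C\c4ccc(O)cc4)C(=O)O[C@]34C=C[C@H]1[C@H]24 | target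

---

**Step count:** 19 steps in total. Longest linear sequence: 18 steps (steps 1–10 and 12–19); step 11 is a one‑step side branch.

**Three steps most likely to fail, with fallbacks**

1. **Step 7** (seleno‑induced ring expansion: facial control at C8 and chemoselectivity against the ring‑B alkene). Fallback: abandon the cyclobutanone logic. Mask ring B as the diol acetonide (dihydroxylate acetate 4), make the kinetic enol triflate of the ketone, Negishi‑couple with BrZnCH2CH2CO2Et, epoxidise the C7=C8 alkene from the convex face, open with PhSe⁻ and eliminate the selenoxide. The resulting convex‑face tertiary allylic alkoxide lactonises to the same spirolactone with C6=C7 in place.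

2. **Step 14** (site‑selective dihydroxylation late in the route, followed by lactol formation in step 15). Fallback: move ring‑B cleavage forward to lactone 10, where only two alkenes compete. Dihydroxylate, cleave with periodate and lock the lactol as its C1–O‑TBS silyl acetal. Carry this through sulfenylation, aldol and elimination; fluoride then unmasks the C1 alkoxide and triggers the oxa‑Michael/E1cB closure directly.

3. **Step 18** (with step 17: C4 acylation and basic haloform methanolysis on the base‑sensitive arylidene lactone). Fallback: introduce the C4 carbon as a formyl group by Vilsmeier–Haack formylation of enol ether 18 (POCl3/DMF), then Pinnick oxidation and TMSCHN2 esterification. This avoids trichloromethyl ketone chemistry and basic methanol entirely.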